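The para-disubstituted benzene ring, the only ring, is built and not bought. Its 1,4-pattern, C1 carrying the CH2CH2O-acyl chain and C4 the OH, is that of a 4-substituted cyclohex-2-enone, so the route rests on disconnecting the arene bonds C1–C6 and C2–C3. One Robinson annulation joins the ester aldehyde 4-oxobutyl tetracontanoate (its α-carbon becomes C1, its CHO carbon C2) with methyl vinyl ketone (CH3 becomes C3, C=O becomes C4) and closes the six-membered carbocycle with the C40 ester already in place. Aerobic palladium dehydrogenation then aromatises the ring and reveals the phenol in the last step, without any protecting group.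

Key step: step 4

Remark: the target has no stereocentre and no stereogenic double bond, so it is a single achiral compound and no enantiocontrol is needed; the one sp3 stereocentre that appears in 11–13 is removed in step 5.

Step 1
Reactants: 1 1-bromodocosane; 2 18-bromooctadecanoic acid
Product: 5 tetracontanoic acid, via docosylmagnesium bromide 3 (not isolated), via chloromagnesium 18-bromooctadecanoate 4 (not isolated)
Conditions: 1 (1.3 equiv), Mg, THF, 45 °C; 2, MeMgCl (1.0 equiv), THF, −20 °C; combine, Li2CuCl4 (3 mol%), THF, −10 °C → rt; aq. HCl
Reagents that add atoms: none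
Why: Copper-catalysed sp3–sp3 cross-coupling of a primary alkyl Grignard reagent with a primary ω-bromoalkanoate salt (Kochi-type coupling) is an established one-step chain extension of fatty acids, the magnesium carboxylate being inert to the Grignard reagent and the product acid being separable from hydrocarbon by-products by crystallisation.

Step 2
Reactants: 5 tetracontanoic acid; 6 1,4-butanediol
Product: 8 4-hydroxybutyl tetracontanoate, via tetracontanoyl chloride 7 (not isolated)
Conditions: (COCl)2 (1.5 equiv), DMF (cat.), toluene, 50 °C; evaporate; 6 (10 equiv), pyridine (2 equiv), THF, 50 °C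
Reagents that add atoms: none
Why: Acid chloride formation followed by nucleophilic acyl substitution on a tenfold excess of the symmetrical diol should give mainly the mono-ester, and the excess diol is removed by washing with water or methanol.

Step 3
Reactants: 8 4-hydroxybutyl tetracontanoate
Product: 9 4-oxobutyl tetracontanoate
Conditions: Dess–Martin periodinane (1.3 equiv), CHCl3, 35 °C
Reagents that add atoms: none
Why: Dess–Martin oxidation of a primary alcohol stops at the aldehyde under neutral, anhydrous, non-cryogenic conditions, so the waxy substrate stays dissolved and the ester is not touched.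

Step 4
Reactants: 9 4-oxobutyl tetracontanoate; 10 methyl vinyl ketone
Product: 13 2-(4-oxocyclohex-2-en-1-yl)ethyl tetracontanoate, via 3-formyl-6-oxoheptyl tetracontanoate 11 (not isolated), via 2-(2-hydroxy-4-oxocyclohexyl)ethyl tetracontanoate 12 (not isolated)
Conditions: 10 (1.5 equiv), (S)-2-(methoxydiphenylmethyl)pyrrolidine (10 mol%), ethyl 3,4-dihydroxybenzoate (20 mol%), toluene, 35 °C; evaporate excess 10; p-TsOH·H2O (30 mol%), toluene, 80 °C
Reagents that add atoms: none
Why: The secondary amine condenses with aldehyde 9 to an enamine whose nucleophilic carbon (the aldehyde α-carbon, future arene C1) adds to the terminal carbon of the vinyl ketone (future C6) to give keto aldehyde 11 after hydrolysis; the acid then enolises the methyl ketone towards CH3 (future C3), which attacks the aldehyde carbon (future C2), and aldol 12 loses water to give the conjugated enone. The closest known reaction type is the amine-catalysed Michael addition of unbranched aldehydes to vinyl ketones followed by aldol condensation, that is, an organocatalytic Robinson annulation to 4-substituted cyclohex-2-enones. The one ring is closed in a 6-(enolendo)-exo-trig aldol mode. The new stereocentre at the chain-bearing ring carbon is influenced by the catalyst but is left uncontrolled on purpose, because it becomes sp2 in step 5, so any enantiomer or the racemate of the catalyst serves. Mono-addition is needed and should be secured by the bulky catalyst, which converts the α-branched adduct 11 into an enamine only slowly; closure through the methyl side is needed and is secured because every other enol of 11 could only form a four-membered ring. The ester is a spectator under both the amine stage and the sulfonic acid stage, which is why a hydroxide-mediated aldol closure is avoided.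

Step 5
Reactants: 13 2-(4-oxocyclohex-2-en-1-yl)ethyl tetracontanoate
Product: 15 2-(4-hydroxyphenyl)ethyl tetracontanoate, via 2-(4-oxocyclohexa-2,5-dien-1-yl)ethyl tetracontanoate 14 (not isolated)
Conditions: Pd(TFA)2 (5 mol%), 2-(dimethylamino)pyridine (10 mol%), p-TsOH·H2O (20 mol%), O2 (1 atm), DMSO/PhCl (1:1), 80 °C
Reagents that add atoms: none
Why: Palladium(II)-catalysed aerobic dehydrogenation of a cyclohexenone (Pd-enolate formation at the α'-CH2, then β-hydride elimination) should give the 2,5-dienone 14, whose remaining ring C–H allows tautomerisation to the phenol, while the ester and the saturated chain are inert.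

Compound list
1 | 1-bromodocosane | CCCCCCCCCCCCCCCCCCCCCCBr | starting material
2 | 18-bromooctadecanoic acid | OC(=O)CCCCCCCCCCCCCCCCCBr | starting material
3 | docosylmagnesium bromide (not isolated) | CCCCCCCCCCCCCCCCCCCCCC[Mg]Br | intermediate
4 | chloromagnesium 18-bromooctadecanoate (not isolated) | BrCCCCCCCCCCCCCCCCCC(=O)O[Mg]Cl | intermediate
5 | tetracontanoic acid | CCCCCCCCCCCCCCCCCCCCCCCCCCCCCCCCCCCCCCCC(=O)O | intermediate
6 | 1,4-butanediol | OCCCCO | starting material
7 | tetracontanoyl chloride (not isolated) | CCCCCCCCCCCCCCCCCCCCCCCCCCCCCCCCCCCCCCCC(=O)Cl | intermediate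
8 | 4-hydroxybutyl tetracontanoate | CCCCCCCCCCCCCCCCCCCCCCCCCCCCCCCCCCCCCCCC(=O)OCCCCO | intermediate
9 | 4-oxobutyl tetracontanoate | CCCCCCCCCCCCCCCCCCCCCCCCCCCCCCCCCCCCCCCC(=O)OCCCC=O | intermediate
10 | methyl vinyl ketone (but-3-en-2-one) | CC(=O)C=C | starting material
11 | 3-formyl-6-oxoheptyl tetracontanoate (not isolated; configuration at C3 undefined) | CCCCCCCCCCCCCCCCCCCCCCCCCCCCCCCCCCCCCCCC(=O)OCCC(C=O)CCC(C)=O | intermediate
12 | 2-(2-hydroxy-4-oxocyclohexyl)ethyl tetracontanoate (not isolated; mixture of stereoisomers) | CCCCCCCCCCCCCCCCCCCCCCCCCCCCCCCCCCCCCCCC(=O)OCCC1CCC(=O)CC1O | intermediate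
13 | 2-(4-oxocyclohex-2-en-1-yl)ethyl tetracontanoate (configuration at ring C1 undefined and irrelevant) | CCCCCCCCCCCCCCCCCCCCCCCCCCCCCCCCCCCCCCCC(=O)OCCC1C=CC(=O)CC1 | intermediate
14 | 2-(4-oxocyclohexa-2,5-dien-1-yl)ethyl tetracontanoate (not isolated) | CCCCCCCCCCCCCCCCCCCCCCCCCCCCCCCCCCCCCCCC(=O)OCCC1C=CC(=O)C=C1 | intermediate
15 | 2-(4-hydroxyphenyl)ethyl tetracontanoate (achiral) | CCCCCCCCCCCCCCCCCCCCCCCCCCCCCCCCCCCCCCCC(=O)OCCc1ccc(O)cc1 | target

Total step count: 5
Longest linear sequence: 5 steps (1 and 2 → 5 → 8 → 9 → 13 → 15)

Steps most likely to fail

Step 4. At the dilution that the waxy aldehyde needs, enamine formation may be slow, so self-aldol condensation of the aldehyde and polymerisation of the vinyl ketone may outrun the Michael addition. The acid-promoted closure may also stall before dehydration. The fallback replaces the catalytic cascade by a stoichiometric, stepwise Stork enamine annulation; it sets out from 9 and comes back at 13. Aldehyde 9 would be condensed with pyrrolidine (1.2 equiv, K2CO3, toluene, 0 °C to rt) to the enamine (E)-4-(pyrrolidin-1-yl)but-3-en-1-yl tetracontanoate F1, which is freed from excess amine. F1 would then be treated with 10 in toluene at rt, and the adduct hydrolysed and cyclised with an AcOH/NaOAc buffer in aqueous THF at 70 °C. This should give 13 by way of 11, with the free aldehyde never exposed to amine and enone at the same time.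

Step 5. Poor mixing of the lipid with the polar medium may starve the palladium catalyst of substrate, so that the catalyst aggregates and conversion stalls; over-oxidation of the electron-rich phenol is a lesser risk. The fallback replaces catalytic dehydrogenation by a Saegusa–Ito oxidation; it sets out from 13 and comes back at 15. Enone 13 would be silylated under soft enolisation (TMSOTf, Et3N, CH2Cl2, 0 °C) to the dienol ether 2-[4-(trimethylsilyloxy)cyclohexa-2,4-dien-1-yl]ethyl tetracontanoate F2. F2 would be oxidised with Pd(OAc)2 (1.0 equiv, MeCN/THF, 40 °C) to dienone 14, which should tautomerise in the flask to 15.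

Step 1. The long-chain organomagnesium reagent and the carboxylate salt may precipitate at low temperature, slowing the cross-coupling so that homocoupling and simple protonation of the Grignard reagent dominate. The fallback replaces the copper-catalysed coupling by acetylide alkylation and hydrogenation; it sets out from 1 and comes back at 5. Commercial 17-octadecynoic acid would be deprotonated twice (n-BuLi, 2.1 equiv, THF/DMPU, −40 °C) to dilithium octadec-17-yn-18-ide-1-oate F3, used in the flask. F3 would be alkylated with 1 (rt to 40 °C; aq. HCl work-up) to tetracont-17-ynoic acid F4. Hydrogenation of F4 (H2, Pd/C, THF, 50 °C) should give 5.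

Further compounds
F1 | step 4 | (E)-4-(pyrrolidin-1-yl)but-3-en-1-yl tetracontanoate | CCCCCCCCCCCCCCCCCCCCCCCCCCCCCCCCCCCCCCCC(=O)OCC/C=C/N1CCCC1
F2 | step 5 | 2-[4-(trimethylsilyloxy)cyclohexa-2,4-dien-1-yl]ethyl tetracontanoate | CCCCCCCCCCCCCCCCCCCCCCCCCCCCCCCCCCCCCCCC(=O)OCCC1CC=C(O[Si](C)(C)C)C=C1
F3 | step 1 | dilithium octadec-17-yn-18-ide-1-oate (dilithio derivative of 17-octadecynoic acid) | [Li]C#CCCCCCCCCCCCCCCCC(=O)O[Li]
F4 | step 1 | tetracont-17-ynoic acid | CCCCCCCCCCCCCCCCCCCCCCC#CCCCCCCCCCCCCCCCC(=O)O
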